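## Structural features

Ring positions are labelled as follows: ring B carries the methyl ester at B1, methyl at B2, the acyloxy oxygen at B3, hydroxyl at B4, methyl at B5 and hydroxyl at B6; ring A carries the depside carbonyl at A1, methyl at A2, hydrogen at A3, hydroxyl at A4, formyl at A5 and hydroxyl at A6. The target is a depside: two benzene rings joined only by an aryl ester from the A1 carbonyl to the B3 oxygen. It has no stereocentre, so every selectivity question is one of position or chemoselectivity. Ring A is a haematommic acid unit whose aldehyde sits between two phenols and is hydrogen-bonded to both. Ring B is hexasubstituted, with a salicylate on one edge, a catechol mono-ester on the other and para-related oxygens at B3 and B6. The fragile points are three: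
- the aryl ester, which is hard to make because both partners are di-ortho-substituted, and which can shift from B3 to B4 under base once the B4 hydroxyl is free;
- the aldehyde, which is open to reduction and base-induced disproportionation;
- the oxygen-rich ring B, which oxidises easily when its phenols are free.

The real difficulty is ring B, whose three oxygens must be told apart so that only B3 is acylated. The key step exploits the B3/B6 para-dioxygen pattern with the B4 oxygen and B5 methyl between them. This is the imprint of a 2,4-dioxygenated 3-methylfuran that has taken up the B1–B2 two-carbon unit across its 2- and 5-positions and opened its oxygen bridge, leaving B6 silylated, B4 benzylated and B3 alone free.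

## Logic of the disconnections

**14 to 13.** The three O–benzyl bonds at A4, A6 and B4 are cut last. All three phenols must stay masked through acylation and desilylation, and a single acidic operation frees them without any base that could move the ester from B3 to B4. The skeleton is unchanged, but every earlier step is freed of free-phenol chemistry. The forward step must cleave aryl benzyl ethers without reducing the aldehyde and without touching either ester.

**13 to 12.** The O–Si bond at B6 is cut. The silyl group is what the ring-forming step leaves on B6, and keeping it through the coupling makes B3 the only nucleophilic oxygen. It is removed while B4 is still benzylated, so the phenoxide formed has no neighbouring ester to attack. The forward step needs a buffered fluoride source that spares the aryl ester.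

**12 to 6 and 11.** The ester C–O bond between the A1 carbonyl and the B3 oxygen is cut. This is the convergent cut and gives two halves of similar size, each made independently. The forward step must join a di-ortho-substituted acyl donor to a phenol flanked by methyl and benzyloxy, so it needs the most reactive acyl derivative and nucleophilic catalysis.

**6 to 3 and 4, through 5.** The B2–B3 and B1–B6 bonds are cut and the B3 oxygen is reconnected to B6 as a bridge. The hexasubstituted benzene falls back to a five-membered diene and a four-carbon alkyne that already hold all six substituents. The forward step must pair the unsubstituted diene terminus with the methyl-bearing alkyne carbon, and the bridge must open at the silyloxy bridgehead.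

**3 to 2 to 1.** The O–Si bond and then the O–benzyl bond are cut, leading back to a purchasable vinylogous acid. The forward steps need O- rather than C-benzylation, and silylation with removal of the ring CH2 proton.

**11 to 10 to 9 to 8 to 7.** In turn the C–Cl bond, the methyl ester O–CH3 bond (as a hydrolysis), the two O–benzyl bonds and the A5–CHO bond are cut, ending at a purchasable resorcinol ester. The forward formylation must go between the two hydroxyls (A5) and not to A3, and the hydrolysis of the hindered ester must spare the aldehyde.

## Other disconnections considered

**Alternative 1:** The cut is through B1–B2 and B5–B6, taking ring B back to (Z)-4-(benzyloxy)hex-4-en-3-one A1 and dimethyl malonate A2. Forward, the malonate anion adds to the β-carbon of A1. The ethyl-ketone enolate then closes on one ester (Michael addition, then Dieckmann-type Claisen condensation) to give the dione A3, which must be dehydrogenated to the resorcinol A4.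

- In favour: cheap acyclic reagents, ordinary enolate chemistry and no moisture-sensitive diene. Every substituent position is fixed by connectivity, so there is no regiochemical question. On that point it is the better of the two plans, because the chosen cycloaddition relies on an electronic bias.
- Against: A3 is one oxidation level below the arene. Its B3 benzyloxy group can leave as benzyl alcohol, which aromatizes the ring without an oxidant to the deoxy compound A5 and deletes the oxygen that B3 needs.
- Against: the protection pattern comes out inverted. In A4, B3 is benzylated and B4/B6 are free, so a second protecting group and a selective debenzylation would be needed before acylation.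
- Against: A1 needs its own synthesis with control of alkene geometry.
- Comparison: both plans put all six substituents on ring B. The mechanism is ionic and stepwise rather than a cycloaddition with fragmentation. The chosen plan reaches the correctly differentiated phenol in three steps, whereas this one needs annulation, oxidation, reprotection and deprotection on top of the enone synthesis.

**Alternative 2:** The cut is through A5–A6, A3–A4 and A1–A6, so ring A is assembled around the formyl carbon. Forward, photochemical Wolff rearrangement of the diazoketone A6 gives a vinylketene. This adds the siloxyalkyne A7 in a [2+2] step, and cyclobutenone opening with 6π closure gives the benzoate A8.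

- In favour: the formyl carbon arrives as an acetal fixed between the two oxygens, so electrophilic formylation and its regiochemistry are avoided. That is better than step 4 of the chosen plan.
- In favour: the carboxyl arrives as a benzyl ester that can be freed without hydroxide, which is better than step 6. The ketene and ynol-ether polarity fixes the regiochemistry as firmly as the chosen key step does.
- Against: ring A is the easy ring, reachable from a stock resorcinol ester in one step. The strategic step is spent there, and the hexasubstituted ring B is left unsolved.
- Against: A6 and A7 each need several steps and photochemical equipment, and the acetal next to a free phenol in A8 is acid-labile.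
- Comparison: on structure it addresses the simpler half, on mechanism it is an elegant pericyclic cascade, and on step economy it is clearly longer.

**Alternative 3:** The cut is the A1–A2 bond, so ring A is grown on the ring B oxygen. Forward, the aryl 3,5,7-trioxooctanoate A9, made by acylating the ring B phenol A11 with an acylketene equivalent, undergoes aldol closure of chain C2 on the C7 ketone. Dehydration and enolization then give the orsellinate depside A10.

- In favour: it is biomimetic, and the hindered ester bond is made while the acyl partner is still an unhindered chain. That is easier than joining two di-ortho-substituted partners, as step 8 of the chosen plan must.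
- Against: the aryloxide is a good leaving group. Lactonization of the C5 enol onto the ester (pyranone formation) or Claisen C-acylation would expel A11 and destroy the depside link, so the aldol mode has to win.
- Against: A10 lacks the formyl group, so a late formylation must distinguish A5 from A3 on a sensitive depside.
- Against: A11 still has to be made, so the ring B problem is untouched.
- Comparison: on structure it solves only ring A, on mechanism it is a polyketide aldol with competing acyl-transfer paths, and on step economy it is longer once ring B and the late formylation are counted.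

Key step: step 3

Assumption: the target has no stereocentre; intermediate 5 is racemic and its two bridgehead centres vanish on aromatization, so no stereocontrol is planned.

## Steps

Step 1
Reactants: 1 3-methyltetronic acid
Product: 2 4-(benzyloxy)-3-methylfuran-2(5H)-one
Conditions: BnOH, PPh3, DIAD, THF, 0 °C to rt
Reagents that add atoms: benzyl alcohol, OCc1ccccc1
Why: Mitsunobu O-alkylation of an acidic vinylogous acid; the tetronate oxygen attacks the benzyloxyphosphonium ion, and the neutral conditions avoid the C3-benzylation that benzyl halide with base can cause.

Step 2
Reactants: 2 4-(benzyloxy)-3-methylfuran-2(5H)-one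
Product: 3 4-(benzyloxy)-2-[(tert-butyldimethylsilyl)oxy]-3-methylfuran
Conditions: TBSOTf, Et3N, CH2Cl2, 0 °C; pentane trituration, used directly
Reagents that add atoms: tert-butyldimethylsilyl trifluoromethanesulfonate, CC(C)(C)[Si](C)(C)OS(=O)(=O)C(F)(F)F
Why: Soft enolization (silyl dienol ether formation): the silyl triflate activates the lactone carbonyl, Et3N removes a C5 proton, and the gain of furan aromaticity drives O-silylation.

Step 3
Reactants: 3 4-(benzyloxy)-2-[(tert-butyldimethylsilyl)oxy]-3-methylfuran; 4 methyl but-2-ynoate
Product: 6 methyl 4-(benzyloxy)-2-[(tert-butyldimethylsilyl)oxy]-5-hydroxy-3,6-dimethylbenzoate, via oxanorbornadiene cycloadduct 5 (not isolated)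
Conditions: 4 (excess), PhMe, 110 °C, sealed tube; then silica gel, CH2Cl2, rt
Reagents that add atoms: none
Why: Furan 3 is an s-cis-locked, doubly donor-substituted diene whose unsubstituted C5 receives electron density from both the silyloxy and the benzyloxy oxygen, so C5 bonds to the electrophilic methyl-bearing β-carbon of 4 and the silyloxy-bearing C2 closes on the ester-bearing α-carbon. Whether this is an asynchronous concerted [4+2] cycloaddition or a vinylogous Mukaiyama–Michael addition followed by collapse of the allenoate onto the silyloxocarbenium ion, the six-membered carbocycle is closed intermolecularly in the 4+2 mode as 7-oxanorbornadiene 5. The two bridgehead centres of 5 form as a racemate with the relative configuration forced by the bridge and are destroyed on aromatization, so no element of stereocontrol is required. In 5 the silyloxy bridgehead is a mixed ketal, and heterolysis of its bridging C–O bond gives a silyloxocarbenium ion that is also conjugated with the benzyloxy enol ether, while the oxygen stays on the other bridgehead. Loss of that bridgehead proton aromatizes the ring, so the former furan oxygen becomes the free B3 hydroxyl and the silyl group remains on the B6 oxygen para to it. The closest known reaction type is the Diels–Alder reaction of 2-silyloxyfurans with acetylenic esters followed by opening of the oxabicycle to para-silyloxyphenols. The selectivity needed is regiochemical (ester next to B6, methyl next to B3), secured by matching the nucleophilic C5 with the ynoate β-carbon. The direction of bridge opening is secured by the silyloxy group, which stabilizes a cation only at its own bridgehead.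

Step 4
Reactants: 7 methyl orsellinate
Product: 8 methyl 3-formyl-2,4-dihydroxy-6-methylbenzoate
Conditions: Cl2CHOMe, TiCl4, CH2Cl2, −10 to 0 °C; then aq. HCl
Reagents that add atoms: dichloromethyl methyl ether, COC(Cl)Cl; water, O
Why: Rieche formylation (Friedel–Crafts type); the titanium-bound phenoxides direct the electrophile to A5, which is ortho to both oxygens and activated by the chelated salicylate, while A3 is flanked by the methyl group.

Step 5
Reactants: 8 methyl 3-formyl-2,4-dihydroxy-6-methylbenzoate
Product: 9 methyl 2,4-bis(benzyloxy)-3-formyl-6-methylbenzoate
Conditions: BnBr, K2CO3, DMF, 60 °C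
Reagents that add atoms: benzyl bromide, BrCc1ccccc1
Why: Williamson ether synthesis; both phenoxides are O-alkylated in a dipolar aprotic solvent, warming overcomes the chelation of the A6 hydroxyl, and the non-enolizable aldehyde is inert to carbonate.

Step 6
Reactants: 9 methyl 2,4-bis(benzyloxy)-3-formyl-6-methylbenzoate
Product: 10 2,4-bis(benzyloxy)-3-formyl-6-methylbenzoic acid
Conditions: KOH, MeOH/THF/H2O, 65 °C; then 1 M HCl
Reagents that add atoms: potassium hydroxide, [K+].[OH-]
Why: Saponification of a 2-alkoxy-6-methylbenzoate, a known ester class that needs warming; the aldehyde is shielded by two ortho benzyloxy groups and electron-rich, which disfavours hydroxide addition and disproportionation.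

Step 7
Reactants: 10 2,4-bis(benzyloxy)-3-formyl-6-methylbenzoic acid
Product: 11 2,4-bis(benzyloxy)-3-formyl-6-methylbenzoyl chloride
Conditions: (COCl)2, DMF (cat.), CH2Cl2, 0 °C to rt; evaporate, use crude
Reagents that add atoms: oxalyl chloride, ClC(=O)C(=O)Cl
Why: Acid chloride formation through the catalytic chloroiminium (Vilsmeier-type) species under neutral conditions, which the benzyl ethers and the aryl aldehyde tolerate.

Step 8
Reactants: 6 methyl 4-(benzyloxy)-2-[(tert-butyldimethylsilyl)oxy]-5-hydroxy-3,6-dimethylbenzoate; 11 2,4-bis(benzyloxy)-3-formyl-6-methylbenzoyl chloride
Product: 12 methyl 4-(benzyloxy)-5-{[2,4-bis(benzyloxy)-3-formyl-6-methylbenzoyl]oxy}-2-[(tert-butyldimethylsilyl)oxy]-3,6-dimethylbenzoate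
Conditions: Et3N, DMAP (cat.), CH2Cl2, 0 °C to rt
Reagents that add atoms: none
Why: DMAP-catalysed acylation of a phenol by an acid chloride; the B3 hydroxyl is the only free oxygen nucleophile, and the acylpyridinium ion is reactive enough for the hindered phenol.

Step 9
Reactants: 12 methyl 4-(benzyloxy)-5-{[2,4-bis(benzyloxy)-3-formyl-6-methylbenzoyl]oxy}-2-[(tert-butyldimethylsilyl)oxy]-3,6-dimethylbenzoate
Product: 13 methyl 4-(benzyloxy)-5-{[2,4-bis(benzyloxy)-3-formyl-6-methylbenzoyl]oxy}-2-hydroxy-3,6-dimethylbenzoate
Conditions: TBAF, AcOH, THF, 0 °C
Reagents that add atoms: none
Why: Fluoride-mediated cleavage of an aryl silyl ether; acetic acid buffering protonates the phenoxide at once, and the freed B6 oxygen is para to the aryl ester, so no acyl shift is possible while B4 is still benzylated.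

Step 10
Reactants: 13 methyl 4-(benzyloxy)-5-{[2,4-bis(benzyloxy)-3-formyl-6-methylbenzoyl]oxy}-2-hydroxy-3,6-dimethylbenzoate
Product: 14 methyl 5-[(3-formyl-2,4-dihydroxy-6-methylbenzoyl)oxy]-2,4-dihydroxy-3,6-dimethylbenzoate
Conditions: BCl3, pentamethylbenzene, CH2Cl2, −78 to −30 °C; then H2O (pH 5 buffer)
Reagents that add atoms: none
Why: Lewis-acid debenzylation of aryl benzyl ethers with a non-Lewis-basic cation scavenger; the conditions are non-reducing and non-basic, so the aldehyde, both esters and the position of the B3 ester should be preserved.

## Compound list

1 | 3-methyltetronic acid (4-hydroxy-3-methylfuran-2(5H)-one) | CC1=C(O)COC1=O | starting material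
2 | 4-(benzyloxy)-3-methylfuran-2(5H)-one | CC1=C(OCc2ccccc2)COC1=O | intermediate
3 | 4-(benzyloxy)-2-[(tert-butyldimethylsilyl)oxy]-3-methylfuran | Cc1c(OCc2ccccc2)coc1O[Si](C)(C)C(C)(C)C | intermediate
4 | methyl but-2-ynoate | CC#CC(=O)OC | starting material
5 | methyl 5-(benzyloxy)-1-[(tert-butyldimethylsilyl)oxy]-3,6-dimethyl-7-oxabicyclo[2.2.1]hepta-2,5-diene-2-carboxylate (racemic) | COC(=O)C1=C(C)C2OC1(O[Si](C)(C)C(C)(C)C)C(C)=C2OCc1ccccc1 | intermediate
6 | methyl 4-(benzyloxy)-2-[(tert-butyldimethylsilyl)oxy]-5-hydroxy-3,6-dimethylbenzoate | COC(=O)c1c(C)c(O)c(OCc2ccccc2)c(C)c1O[Si](C)(C)C(C)(C)C | intermediate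
7 | methyl orsellinate (methyl 2,4-dihydroxy-6-methylbenzoate) | COC(=O)c1c(C)cc(O)cc1O | starting material
8 | methyl 3-formyl-2,4-dihydroxy-6-methylbenzoate | COC(=O)c1c(C)cc(O)c(C=O)c1O | intermediate
9 | methyl 2,4-bis(benzyloxy)-3-formyl-6-methylbenzoate | COC(=O)c1c(C)cc(OCc2ccccc2)c(C=O)c1OCc1ccccc1 | intermediate
10 | 2,4-bis(benzyloxy)-3-formyl-6-methylbenzoic acid | OC(=O)c1c(C)cc(OCc2ccccc2)c(C=O)c1OCc1ccccc1 | intermediate
11 | 2,4-bis(benzyloxy)-3-formyl-6-methylbenzoyl chloride | ClC(=O)c1c(C)cc(OCc2ccccc2)c(C=O)c1OCc1ccccc1 | intermediate
12 | methyl 4-(benzyloxy)-5-{[2,4-bis(benzyloxy)-3-formyl-6-methylbenzoyl]oxy}-2-[(tert-butyldimethylsilyl)oxy]-3,6-dimethylbenzoate | COC(=O)c1c(C)c(OC(=O)c2c(C)cc(OCc3ccccc3)c(C=O)c2OCc2ccccc2)c(OCc2ccccc2)c(C)c1O[Si](C)(C)C(C)(C)C | intermediate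
13 | methyl 4-(benzyloxy)-5-{[2,4-bis(benzyloxy)-3-formyl-6-methylbenzoyl]oxy}-2-hydroxy-3,6-dimethylbenzoate | COC(=O)c1c(C)c(OC(=O)c2c(C)cc(OCc3ccccc3)c(C=O)c2OCc2ccccc2)c(OCc2ccccc2)c(C)c1O | intermediate
14 | methyl 5-[(3-formyl-2,4-dihydroxy-6-methylbenzoyl)oxy]-2,4-dihydroxy-3,6-dimethylbenzoate | COC(=O)c1c(C)c(OC(=O)c2c(C)cc(O)c(C=O)c2O)c(O)c(C)c1O | target

## Step count and risk

Total step count: 10. Longest linear sequence: 7 steps (7 to 14 through steps 4, 5, 6, 7, 8, 9 and 10); the ring B branch contributes 6 (steps 1, 2, 3, 8, 9, 10).

**Step 3 (key step).** The β-methyl ynoate is a sluggish dienophile. Furan 3 may desilylate or decompose thermally before it adds, or the first C–C bond may form and the intermediate be protonated instead of closing, which stops at a 5-alkenylbutenolide. Fallback, from 3 back to 6: commercial methyl buta-2,3-dienoate, a more reactive allenic isomer of 4, is used as the dienophile. Its conjugated double bond should add with the same polarity (central carbon to furan C5) in toluene at rt to 60 °C. This should give methyl 5-(benzyloxy)-1-[(tert-butyldimethylsilyl)oxy]-6-methyl-3-methylidene-7-oxabicyclo[2.2.1]hept-5-ene-2-carboxylate F1. Catalytic DBU in CH2Cl2 should then remove the proton next to the ester, open the bridge at the silyloxy bridgehead and move the exocyclic double bond into the ring, arriving at 6.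

**Step 4.** Formylation may go partly to A3 (between hydroxyl and methyl) or occur twice, because both free positions are activated by the two phenols. Fallback, from 7 back to 9: the unchelated A4 hydroxyl is benzylated selectively (BnBr, K2CO3, acetone) to methyl 4-(benzyloxy)-2-hydroxy-6-methylbenzoate F2. Magnesium-phenoxide-directed ortho-formylation (MgCl2, Et3N, paraformaldehyde, MeCN, reflux) can then only reach the one free position ortho to the remaining hydroxyl, giving methyl 4-(benzyloxy)-3-formyl-2-hydroxy-6-methylbenzoate F3. Benzylation of the last hydroxyl (BnBr, K2CO3, DMF) rejoins the route at 9.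

**Step 6.** Hydrolysis of the di-ortho-substituted ester may be slow, and during prolonged heating hydroxide may attack the aldehyde (disproportionation). Fallback, from 9 back to 10: the aldehyde is first masked with ethane-1,2-diol (TsOH, PhMe, water removal) as methyl 2,4-bis(benzyloxy)-3-(1,3-dioxolan-2-yl)-6-methylbenzoate F4. The ester is then hydrolysed under forcing conditions (KOH, DMSO/H2O, 90 °C) to 2,4-bis(benzyloxy)-3-(1,3-dioxolan-2-yl)-6-methylbenzoic acid F5, and dilute HCl in THF removes the acetal to give 10.

**Step 8.** Acyl transfer between a di-ortho-substituted acid chloride and a phenol flanked by methyl and benzyloxy may be slow enough for hydrolysis or decomposition of 11 to compete. Fallback, from 10 and 6 back to 12: direct condensation with trifluoroacetic anhydride in toluene at rt. The mixed anhydride ionizes towards a hindered acylium ion that is captured by the phenol, so the separate chloride and the acylpyridinium pathway are avoided; no new isolated compound is involved.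

**Step 10.** Cleavage of the B4 benzyl ether, which has no ortho carbonyl to assist it, may lag behind the two ring A ethers. Pushing the reaction or a careless work-up may then cause acyl shift from B3 to B4 or ester cleavage. Fallback, from 13 directly to 14: catalytic hydrogenolysis (H2 at 1 atm, Pd/C, EtOAc, rt, stopped at full conversion). This changes the mechanism from Lewis-acid ionization to surface hydrogenolysis and stays neutral throughout; its own hazard is over-reduction of the chelated aldehyde.

## Further compounds

F1 | step 3 | methyl 5-(benzyloxy)-1-[(tert-butyldimethylsilyl)oxy]-6-methyl-3-methylidene-7-oxabicyclo[2.2.1]hept-5-ene-2-carboxylate (racemic, mixture of ester epimers) | COC(=O)C1C(=C)C2OC1(O[Si](C)(C)C(C)(C)C)C(C)=C2OCc1ccccc1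
F2 | step 4 | methyl 4-(benzyloxy)-2-hydroxy-6-methylbenzoate | COC(=O)c1c(C)cc(OCc2ccccc2)cc1O
F3 | step 4 | methyl 4-(benzyloxy)-3-formyl-2-hydroxy-6-methylbenzoate | COC(=O)c1c(C)cc(OCc2ccccc2)c(C=O)c1O
F4 | step 6 | methyl 2,4-bis(benzyloxy)-3-(1,3-dioxolan-2-yl)-6-methylbenzoate | COC(=O)c1c(C)cc(OCc2ccccc2)c(C2OCCO2)c1OCc1ccccc1
F5 | step 6 | 2,4-bis(benzyloxy)-3-(1,3-dioxolan-2-yl)-6-methylbenzoic acid | OC(=O)c1c(C)cc(OCc2ccccc2)c(C2OCCO2)c1OCc1ccccc1
F0 | step 8 | none | none
F0 | step 10 | none | none
A1 | alternative 1 | (Z)-4-(benzyloxy)hex-4-en-3-one | CCC(=O)/C(OCc1ccccc1)=C/C
A2 | alternative 1 | dimethyl malonate | COC(=O)CC(=O)OC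
A3 | alternative 1 | methyl 5-(benzyloxy)-3,6-dimethyl-2,4-dioxocyclohexane-1-carboxylate (mixture of diastereomers) | COC(=O)C1C(C)C(OCc2ccccc2)C(=O)C(C)C1=O
A4 | alternative 1 | methyl 5-(benzyloxy)-2,4-dihydroxy-3,6-dimethylbenzoate | COC(=O)c1c(C)c(OCc2ccccc2)c(O)c(C)c1O
A5 | alternative 1 | methyl 2,4-dihydroxy-3,6-dimethylbenzoate | COC(=O)c1c(C)cc(O)c(C)c1O
A6 | alternative 2 | benzyl (E)-5-diazo-3-methyl-4-oxopent-2-enoate | O=C(OCc1ccccc1)/C=C(\C)C(=O)C=[N+]=[N-]
A7 | alternative 2 | [(3,3-dimethoxyprop-1-yn-1-yl)oxy]triisopropylsilane | COC(OC)C#CO[Si](C(C)C)(C(C)C)C(C)C
A8 | alternative 2 | benzyl 3-(dimethoxymethyl)-2-hydroxy-6-methyl-4-(triisopropylsilyloxy)benzoate | O=C(OCc1ccccc1)c1c(C)cc(O[Si](C(C)C)(C(C)C)C(C)C)c(C(OC)OC)c1O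
A9 | alternative 3 | methyl 2,4-bis(benzyloxy)-3,6-dimethyl-5-[(3,5,7-trioxooctanoyl)oxy]benzoate | COC(=O)c1c(C)c(OC(=O)CC(=O)CC(=O)CC(C)=O)c(OCc2ccccc2)c(C)c1OCc1ccccc1
A10 | alternative 3 | methyl 2,4-bis(benzyloxy)-5-(2,4-dihydroxy-6-methylbenzoyloxy)-3,6-dimethylbenzoate | COC(=O)c1c(C)c(OC(=O)c2c(C)cc(O)cc2O)c(OCc2ccccc2)c(C)c1OCc1ccccc1
A11 | alternative 3 | methyl 2,4-bis(benzyloxy)-5-hydroxy-3,6-dimethylbenzoate | COC(=O)c1c(C)c(O)c(OCc2ccccc2)c(C)c1OCc1ccccc1
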